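## Structural features

The target has three carbocycles and one arene. Ring A is a cyclohexane with an exocyclic methylene. Rings B and C form an octalin whose only alkene is the tetrasubstituted ring-fusion bond. The arene is a 2-substituted hydroquinone: the hydroxyl ortho to the benzylic carbon is free and the oxygen para to it is a hydrogen sulfate. The methine of ring A is joined through a CH2–CH2 link to the quaternary carbon of ring B, and the arene through one CH2 to the quaternary carbon of ring C; these two quaternary carbons sit on the two different sp2 carbons of the ring fusion. Ring A carries three contiguous stereocentres (carbinol S; quaternary carbon S with methyl and 4-methylpent-3-enyl; methine R; hydroxyl and link both cis to the methyl), ring C two contiguous ones (quaternary carbon R next to an S-configured CH–CH3, the two methyls cis), and ring B one isolated quaternary centre (R). The ring B centre and the ring C pair face each other across a planar alkene and ring A is insulated by the link, so three stereochemical domains must be set independently. Fragile are the aryl sulfate (acid), the free phenol and the arene carbon ortho to the benzyl group (either can add to a cation at the ring fusion), the exocyclic methylene (migrates under acid), the three alkenes (no hydrogenation or hydrogenolysis) and the hydroquinone once both oxygens are free. The real difficulty is the pair of all-carbon quaternary stereocentres flanking the tetrasubstituted alkene, followed by the need to tell the two phenolic oxygens apart. The key step exploits the ring B quaternary carbon: it bears a methyl, a one-carbon branch (the first carbon of the link) and a ring CH2 and is bonded to a ring-fusion sp2 carbon, which is the pattern left by C-2 of methacrolein after [4+2] addition to a 1-vinylcyclohexene built from ring C; the CH2–CH2 bond on the far side of ring B is the second bond formed.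

## Logic of the disconnections

33 ⇒ 32 ⇒ 31 ⇒ 30. The aryl O–S bond is cut, together with the two O–Si bonds and the O–benzyl bond that mask the three hydroxyls. The sulfate is the most fragile group and goes on next to last; 30 is neutral and lipophilic, with a separate mask on each oxygen. No late step then has to choose between two phenols. The demand is that the oxygen to be sulfated is freed without hydrogen gas or acid (30 → 31) and that the other two masks leave under conditions an aryl sulfate survives (32 → 33). Two identical ether groups on the hydroquinone would fail both demands, so the two oxygens are differentiated from 1 onwards.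

30 ⇒ 29. The exocyclic C=CH2 bond is cut back to a ketone. The ketone makes the neighbouring methine adjustable and opens the link bond to enolate chemistry. The forward step must methylenate a ketone flanked by a branched carbon without disturbing that methine.

29 ⇒ 27 ⇒ 25 ⇒ 17 + 23. The bond between the ring A methine and the adjacent link carbon is cut. It divides the molecule into two halves of similar size, each with its own stereochemical domain. The forward sequence needs a regiodefined enolate next to a quaternary carbon (24 from 23), its addition to an enolisable aldehyde, loss of water via 26, and a conjugate reduction whose protonation, backed by equilibration of 28, puts the link equatorial in 29.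

23 ⇒ 20 + 21. The bond between the ring A quaternary carbon and the homoprenyl chain is cut. Conjugate addition creates the quaternary centre relative to the existing silyloxy centre and delivers the enolate on the required side as a storable silyl enol ether. The demand is addition anti to the silyloxy group (via 22).

20 ⇒ 19 ⇒ 18 ⇒ 5. The ring ketone is traced to an allylic CH2 and the carbinol centre to an enantioselective ketone reduction. Ring A then comes in three steps from the same bulk enone that supplies ring C. The demand is regioselective allylic oxidation in 19.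

17 ⇒ 16 ⇒ 15. The bond between the two link carbons is cut (one-carbon homologation), because the cycloaddition can deliver only a one-carbon branch on the ring B quaternary carbon. The demand is olefination of a neopentyl aldehyde and a hydrolysis mild enough for the aryl silyl ether.

15 ⇒ 14. The alkene is moved one position out of the ring fusion. A [4+2] reaction necessarily leaves the alkene between the two inner diene carbons, and the shift into the fusion erases the one uncontrolled stereocentre of 14. The forward step must reach the tetrasubstituted isomer without the arene trapping a cation. A cobalt–salen hydride catalyst would be the mildest choice on paper, but such catalysts act on mono- and 1,1-disubstituted alkenes and are not expected to engage this hindered trisubstituted one, so an iodine-mediated equilibration is written.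

14 ⇒ 12 + 13. Two bonds of ring B are cut: quaternary carbon to ring-fusion carbon, and the CH2–CH2 bond opposite. This removes ring B and the isolated quaternary stereocentre in one step and leaves a two-carbon enal and a monocyclic diene. The demands are ortho regiochemistry, reagent-controlled choice of the enal face, and enough reactivity from a diene with a quaternary carbon on its inner position.

12 ⇒ 10 + 11, and 10 ⇒ 8. The vinyl–ring bond is cut, then the enol triflate is traced to the ketone. The only requirement is that 8 enolises on one side only (via 9), which the quaternary α-carbon guarantees.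

8 ⇒ 5 + 4. The β C–CH3 bond and the α C–CH2Ar bond are cut. Both ring C stereocentres and the whole benzyl unit arrive in one operation. The demands are an enantioselective methyl addition and alkylation of the resulting enolate (6, activated as 7) anti to the new methyl, which gives the cis-dimethyl arrangement.

4 ⇒ 3 ⇒ 2 ⇒ 1. Only functional-group changes at the benzylic carbon and one silylation are needed, because 1 already has its two oxygens differentiated.

## Other disconnections considered

Alternative 1: The cut is the bond between the quaternary carbon and the methine of ring A. In the forward step a mild Lewis acid opens the acyclic epoxide A2 at its tertiary carbon; the far carbon of the Z-allylsilane attacks anti through a chair and loss of the silyl group leaves the exocyclic methylene of ring A alcohol A1.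
- In favour: all three ring A centres and the methylene come in one step from epoxide configuration and alkene geometry, with no epimerisable ketone and no late methylenation. On this point A1 is better than the chosen plan, which sets the methine by protonation and needs a separate methylenation.
- Against: A1 ends in a one-carbon CH2O stub. The link must then be made by joining two CH2 groups, one neopentylic on the octalin side and one β-branched on ring A. A displacement there is poor, and an olefination followed by reduction would have to spare the methylene already present.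
- Structure: it solves the smaller half and leaves the octalin with its two quaternary carbons untouched.
- Mechanism: a cationic cyclisation beside a second nucleophilic trisubstituted alkene, against closed-shell enolate chemistry in the chosen plan.
- Step economy: A2 needs an enantioselective epoxidation and a geometrically defined allylsilane, clearly more steps than the four that lead to 23.

Alternative 2: The cut removes two bonds at ring A, quaternary carbon to homoprenyl and methine to link. In the forward step the organocopper reagent made from 22 adds to 20 anti to the silyloxy group and the enolate is intercepted in the same flask by an octalin acetaldehyde, written here in the simple dimethyl ether series as A4, to give aldol adduct A3.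
- In favour: it forms the same two bonds as steps 14 and 15 in one operation and is better by one step; stereocontrol at the quaternary carbon rests on the same anti addition and is equal.
- Against: the most valuable intermediate meets a mixed magnesium–copper enolate and residual organometallic, so direct addition to the aldehyde and proton transfer from its α-CH2 compete.
- Structure: it is a fragment-union tactic; the aldehyde partner A4 still needs its own key step, so it complements the chosen disconnection and does not replace it.
- Mechanism: the same polar steps as the chosen plan. The chosen plan uses the two-flask form (23, then 24) so that a clean, titrated lithium enolate meets 17 as the limiting component.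

Alternative 3: The cut is in ring C: the bond from the benzylic quaternary carbon to the ring fusion and the CH(CH3)–CH2 bond. In the forward step a chiral oxazaborolidinium catalyst brings (E)-2-methylbut-2-enal A7 onto the ring B diene A6 to give octalin aldehyde A5 (ring-fusion epimers), whose formyl carbon is the future benzylic carbon.
- In favour: both ring C centres arise in one catalytic step, the cis-dimethyl relation following from the E geometry. That is better than the chosen plan, which needs conjugate addition plus alkylation. The quaternary centre of A6 would come from a very dependable catalytic conjugate addition (equal or better than step 4). The link already has both carbons, so no homologation is needed. The electron-rich arene is absent during cycloaddition and alkene shift (better).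
- Against: A7 is substituted at both alkene carbons and far less reactive than 13, yet meets a diene of the same hindrance. The aryl group must then be added to a neopentyl aldehyde and the benzylic oxygen removed without acid or hydrogenation, which spends the steps saved.
- Structure: the mirror image of the chosen plan, with ring C built last instead of ring B.
- Mechanism: the same reaction class, the same regiochemical argument and the same later alkene shift, but the whole risk sits on a less reactive dienophile.
- Step economy: about equal.

Key step: step 7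

Assumption 1: the target is drawn as the free aryl hydrogen sulfate and is taken as that acid form, liberated only in the last operation; the corresponding sodium salt is the form suited to storage.
Assumption 2: the catalyst of step 7 is written in the (S)-prolinol series on the basis of the usual formyl C–H···O binding model; if that model pointed to the other face for this diene, the mirror-image catalyst would be the only change.

Abbreviations in names: ArCH2 = {5-(benzyloxy)-2-[(triisopropylsilyl)oxy]phenyl}methyl; TBS = tert-butyldimethylsilyl; TIPS = triisopropylsilyl; Oct = (1R,5R,6S)-5-(ArCH2)-1,5,6-trimethyl-1,2,3,4,5,6,7,8-octahydronaphthalen-1-yl.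

## Route

Step 1
Reactants: 1 5-(benzyloxy)-2-hydroxybenzaldehyde
Product: 2 5-(benzyloxy)-2-[(triisopropylsilyl)oxy]benzaldehyde
Conditions: TIPSCl, imidazole, DMF, 20 °C
Reagents that add atoms: triisopropylsilyl chloride CC(C)[Si](Cl)(C(C)C)C(C)C
Why: Silylation of a phenol; the bulky aryl silyl ether is chosen because it should survive the bases, the Lewis acid and the dilute acid of the route and leave with fluoride at the end.

Step 2
Reactants: 2 5-(benzyloxy)-2-[(triisopropylsilyl)oxy]benzaldehyde
Product: 3 {5-(benzyloxy)-2-[(triisopropylsilyl)oxy]phenyl}methanol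
Conditions: NaBH4, MeOH/THF, 0 °C
Reagents that add atoms: none
Why: Borohydride reduction of an aromatic aldehyde; at 0 °C the hindered silyl group is not expected to migrate to the new alkoxide.

Step 3
Reactants: 3 {5-(benzyloxy)-2-[(triisopropylsilyl)oxy]phenyl}methanol
Product: 4 [4-(benzyloxy)-2-(bromomethyl)phenoxy]triisopropylsilane (ArCH2Br)
Conditions: CBr4, PPh3, CH2Cl2, 0 °C
Reagents that add atoms: carbon tetrabromide BrC(Br)(Br)Br
Why: Appel bromination of a benzylic alcohol under neutral conditions that spare the aryl silyl ether.

Step 4
Reactants: 5 2-methylcyclohex-2-en-1-one; 4 ArCH2Br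
Product: 8 (2R,3S)-2-(ArCH2)-2,3-dimethylcyclohexan-1-one, via dimethylaluminium enolate 6 (not isolated), via lithium aluminate enolate 7 (not isolated)
Conditions: Me3Al, copper thiophene-2-carboxylate (2 mol%), chiral biphenol-based phosphoramidite (4 mol%, enantiomer giving 3S), Et2O, −30 °C; then MeLi, THF/DMPU, −30 °C; then 4, −30 → 20 °C
Reagents that add atoms: trimethylaluminium C[Al](C)C
Why: Copper-catalysed asymmetric conjugate addition of Me3Al to a 2-substituted cyclohexenone sets the S methine under ligand control. Aluminium enolate 6, made nucleophilic as aluminate 7, is alkylated by the benzylic bromide on the face opposite the new methyl (axial attack on the half-chair with pseudoaxial 3-methyl), which gives the cis-dimethyl 2R,3S ketone.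

Step 5
Reactants: 8 (2R,3S)-2-(ArCH2)-2,3-dimethylcyclohexan-1-one
Product: 10 (5S,6R)-6-(ArCH2)-5,6-dimethylcyclohex-1-en-1-yl trifluoromethanesulfonate, via potassium enolate 9 (not isolated)
Conditions: KN(SiMe3)2, THF, −78 °C; then PhNTf2, −78 → 0 °C
Reagents that add atoms: N-phenylbis(trifluoromethanesulfonimide) O=S(=O)(N(c1ccccc1)S(=O)(=O)C(F)(F)F)C(F)(F)F
Why: The ketone can enolise only away from the quaternary carbon, so O-sulfonylation of enolate 9 gives a single enol triflate without touching either stereocentre.

Step 6
Reactants: 10 (5S,6R)-6-(ArCH2)-5,6-dimethylcyclohex-1-en-1-yl trifluoromethanesulfonate; 11 vinylboronic acid pinacol ester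
Product: 12 ring C diene, [4-(benzyloxy)-2-{[(1R,6S)-2-ethenyl-1,6-dimethylcyclohex-2-en-1-yl]methyl}phenoxy]triisopropylsilane
Conditions: Pd(PPh3)4 (5 mol%), K3PO4, dioxane/H2O 10:1, 70 °C
Reagents that add atoms: none
Why: Suzuki coupling of an enol triflate with a vinylboronate; aryl silyl and benzyl ethers are inert to zerovalent palladium and phosphate base.

Step 7
Reactants: 12 ring C diene; 13 methacrolein
Product: 14 (1S,5R,6S)-5-(ArCH2)-1,5,6-trimethyl-1,2,3,5,6,7,8,8a-octahydronaphthalene-1-carbaldehyde (both configurations at C-8a)
Conditions: 13 (3 equiv), oxazaborolidinium triflimide from (S)-α,α-diphenylprolinol, o-tolylboronic acid and Tf2NH (20 mol%, slight deficit of Tf2NH), CH2Cl2, −78 → −40 °C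
Reagents that add atoms: none
Why: A concerted but asynchronous [4+2] cycloaddition in which the boron cation binds the formyl oxygen of s-trans methacrolein; the closest known reaction type is the oxazaborolidinium-catalysed addition of 2-substituted acroleins to 1- and 2-alkyl dienes. Ring B is closed by intermolecular [4+2]: the enal CH2 bonds to the vinyl CH2 terminus and C-2 of the enal to the ring CH terminus, both bonds in one suprafacial event. This ortho orientation follows from the larger diene HOMO coefficient at the unsubstituted vinyl terminus (the 1-alkyl substituent outweighs the 2-alkyl one) and is reinforced by Lewis acid activation. The quaternary carbon on the inner diene position destabilises the s-trans rotamer, so the diene sits s-cis and should react despite its bulk. The new quaternary stereocentre is fixed by the catalyst alone, which shields one face of the bound enal so that the diene adds to the Re face of C-2, giving 1S. The ring C centres lie next to the inner diene carbon, remote from both bonding termini, so they can bias only the diene face. The ring-fusion methine (C-8a) is not controlled, and because step 8 removes it, endo and exo adducts from either diene face converge. The selectivities needed are therefore regiochemistry and enal face only; the substrate has no basic or acidic group, and the deficit of Tf2NH keeps free acid away from the diene and the electron-rich arene.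

Step 8
Reactants: 14 octalin aldehyde (C-8a epimers)
Product: 15 (1S,5R,6S)-5-(ArCH2)-1,5,6-trimethyl-1,2,3,4,5,6,7,8-octahydronaphthalene-1-carbaldehyde
Conditions: I2 (10 mol%), benzene, 80 °C
Reagents that add atoms: none
Why: Iodine (trace HI) equilibrates a trisubstituted octalin alkene to the tetrasubstituted ring-fusion isomer, expected to be the most stable of the positional isomers within reach; the aldehyde has no α-hydrogen and the two quaternary centres cannot epimerise. The shift removes C-8a as a stereocentre, and in a non-polar medium with iodide as counter-ion proton loss should outrun capture of the tertiary cation by the arene.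

Step 9
Reactants: 15 tetrasubstituted octalin aldehyde
Product: 16 (1R,5R,6S)-5-(ArCH2)-1-(2-methoxyethenyl)-1,5,6-trimethyl-1,2,3,4,5,6,7,8-octahydronaphthalene (E/Z)
Conditions: Ph3P(Cl)CH2OMe, NaN(SiMe3)2, THF, 0 → 20 °C
Reagents that add atoms: (methoxymethyl)triphenylphosphonium chloride COC[P+](c1ccccc1)(c1ccccc1)c1ccccc1.[Cl-]
Why: Wittig reaction of a non-enolisable neopentyl aldehyde with the small methoxymethylene ylide; the enol ether geometry is irrelevant.

Step 10
Reactants: 16 enol ether
Product: 17 2-(Oct)acetaldehyde
Conditions: 1 M aq. HCl, THF, 20 °C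
Reagents that add atoms: water O
Why: Enol ether hydrolysis in dilute acid at room temperature is far faster than any reaction of the aryl silyl ether, the benzyl ether or the hindered tetrasubstituted alkene.

Step 11
Reactants: 5 2-methylcyclohex-2-en-1-one
Product: 18 (S)-2-methylcyclohex-2-en-1-ol
Conditions: (R)-2-methyl-CBS-oxazaborolidine (10 mol%), catecholborane, toluene, −78 °C
Reagents that add atoms: none
Why: CBS reduction; the α-methylvinyl arm acts as the large group, so the (R)-catalyst should deliver hydride to give the S allylic alcohol by 1,2-reduction.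

Step 12
Reactants: 18 (S)-2-methylcyclohex-2-en-1-ol
Product: 19 (S)-tert-butyldimethyl[(2-methylcyclohex-2-en-1-yl)oxy]silane
Conditions: TBSCl, imidazole, DMF, 20 °C
Reagents that add atoms: tert-butyldimethylsilyl chloride CC(C)(C)[Si](C)(C)Cl
Why: Standard silylation of a secondary allylic alcohol; the silyl ether later directs the conjugate addition and masks the alcohol until the last step.

Step 13
Reactants: 19 TBS ether of (S)-2-methylcyclohex-2-en-1-ol
Product: 20 (S)-4-[(tert-butyldimethylsilyl)oxy]-3-methylcyclohex-2-en-1-one
Conditions: Rh2(cap)4 (1 mol%, cap = caprolactamate), t-BuOOH (70% aq., 5 equiv), K2CO3, CH2Cl2, 20 °C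
Reagents that add atoms: tert-butyl hydroperoxide CC(C)(C)OO
Why: Radical allylic oxidation; hydrogen abstraction from the ring CH2 next to the unsubstituted alkene carbon gives the most stabilised allyl radical, which is oxygenated at its secondary end to the β-methyl enone. The C–H on the silyloxy carbon is shielded by the silyl group and the stereocentre is not touched.

Step 14
Reactants: 20 (S)-4-(TBSO)-3-methylcyclohex-2-en-1-one; 21 5-bromo-2-methylpent-2-ene
Product: 23 (3S,4S)-4-(TBSO)-3-methyl-3-(4-methylpent-3-en-1-yl)-1-[(trimethylsilyl)oxy]cyclohex-1-ene, via homoprenylmagnesium bromide 22 (not isolated)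
Conditions: 21, Mg, THF, 20 °C; then CuBr·SMe2 (10 mol%), Me3SiCl, DMPU, 20, THF, −78 °C; Et3N, pentane work-up
Reagents that add atoms: chlorotrimethylsilane C[Si](C)(C)Cl
Why: Copper-catalysed, silyl chloride-accelerated conjugate addition of a Grignard reagent; the nucleophile adds to the β-carbon on the face opposite the neighbouring silyloxy group, which sets the quaternary carbon (S, chain trans to oxygen). The silyl chloride traps the enolate regiospecifically on the side of the quaternary carbon.

Step 15
Reactants: 23 ring A silyl enol ether; 17 2-(Oct)acetaldehyde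
Product: 25 (3S,4S)-4-(TBSO)-2-[1-hydroxy-2-(Oct)ethyl]-3-methyl-3-(4-methylpent-3-en-1-yl)cyclohexan-1-one (epimers at C-2 and at the carbinol carbon), via lithium enolate 24 (not isolated)
Conditions: 23 (1.5 equiv), MeLi, THF, 0 °C; then 17, −78 °C; aq. NH4Cl
Reagents that add atoms: none
Why: MeLi cleaves the trimethylsilyl enol ether to the regiodefined lithium enolate 24, which undergoes aldol addition at −78 °C. The two new centres need no control because one is removed in step 16 and the other is reset in step 17.

Step 16
Reactants: 25 β-hydroxy ketone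
Product: 27 (3S,4S)-4-(TBSO)-3-methyl-3-(4-methylpent-3-en-1-yl)-2-[2-(Oct)ethylidene]cyclohexan-1-one (either alkene geometry), via mesylate 26 (not isolated)
Conditions: MsCl, Et3N, CH2Cl2, 0 °C; then DBU, 20 °C
Reagents that add atoms: none
Why: Mesylation followed by E1cB elimination through the ketone enolate gives the conjugated exocyclic enone; anhydrous amine bases leave the aryl silyl ether intact.

Step 17
Reactants: 27 exocyclic enone
Product: 29 (2S,3S,4S)-4-(TBSO)-3-methyl-3-(4-methylpent-3-en-1-yl)-2-[2-(Oct)ethyl]cyclohexan-1-one, via ketone epimer mixture 28 (not isolated)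
Conditions: [(Ph3P)CuH]6, toluene, H2O (2 equiv), 20 °C; then DBU, toluene, 40 °C
Reagents that add atoms: none
Why: Copper hydride conjugate reduction is selective for the enone over the three isolated alkenes. Protonation of the enolate from the face opposite the pseudoaxial ring methyl (silyloxy and homoprenyl groups equatorial) and base equilibration of 28 both place the link equatorial, cis to the methyl, which is the 2S configuration.

Step 18
Reactants: 29 ring A ketone
Product: 30 (1S,2S,3R)-configured TBS ether: tert-butyldimethylsilyl ether of 2-methyl-4-methylidene-2-(4-methylpent-3-en-1-yl)-3-[2-(Oct)ethyl]cyclohexan-1-ol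
Conditions: Ph3PCH3Br, KN(SiMe3)2, THF, 0 → 40 °C
Reagents that add atoms: methyltriphenylphosphonium bromide C[P+](c1ccccc1)(c1ccccc1)c1ccccc1.[Br-]
Why: Wittig methylenation with an alkoxide-free ylide, a reaction that tolerates α-branched cyclohexanones; the α-substituent already has its preferred orientation, so reversible enolisation should not erode it.

Step 19
Reactants: 30 fully protected methylene compound
Product: 31 phenol: 30 with the benzyl ether replaced by a free hydroxyl (4-hydroxy position para to the silyloxy group)
Conditions: LiDBB (lithium 4,4'-di-tert-butylbiphenylide), THF, −78 °C; aq. NH4Cl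
Reagents that add atoms: none
Why: Reductive single-electron cleavage of an aryl benzyl ether at −78 °C; isolated alkenes and silyl ethers are not reduced, so hydrogenolysis is avoided.

Step 20
Reactants: 31 phenol
Product: 32 sodium aryl sulfate: 31 with the free hydroxyl converted into OSO3Na
Conditions: SO3·pyridine, pyridine, 20 °C; then aq. NaHCO3
Reagents that add atoms: sulfur trioxide–pyridine complex [O-]S(=O)(=O)[n+]1ccccc1; sodium hydrogen carbonate [Na+].OC([O-])=O
Why: O-Sulfonation of the only free hydroxyl; the site is fixed by the protecting groups, not by a steric preference between two phenols.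

Step 21
Reactants: 32 sodium aryl sulfate
Product: 33 target, (1S,2S,3R)-3-{2-[(1R,5R,6S)-5-{[2-hydroxy-5-(sulfooxy)phenyl]methyl}-1,5,6-trimethyl-1,2,3,4,5,6,7,8-octahydronaphthalen-1-yl]ethyl}-2-methyl-4-methylidene-2-(4-methylpent-3-en-1-yl)cyclohexan-1-ol
Conditions: Bu4NF, THF, 0 → 40 °C; then sulfonic acid resin (H+ form), MeOH, 0 °C
Reagents that add atoms: none
Why: Fluoride cleaves the aryl triisopropylsilyl and the alkyl tert-butyldimethylsilyl ethers, while aryl sulfate monoester anions are stable to fluoride and base. A brief cold cation exchange then gives the acid form without time for the phenol or the methylene to react at the acid-sensitive alkenes.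

## Compound list

1 | 5-(benzyloxy)-2-hydroxybenzaldehyde | O=Cc1cc(OCc2ccccc2)ccc1O | starting material
2 | 5-(benzyloxy)-2-[(triisopropylsilyl)oxy]benzaldehyde | O=Cc1cc(OCc2ccccc2)ccc1O[Si](C(C)C)(C(C)C)C(C)C | intermediate
3 | {5-(benzyloxy)-2-[(triisopropylsilyl)oxy]phenyl}methanol | OCc1cc(OCc2ccccc2)ccc1O[Si](C(C)C)(C(C)C)C(C)C | intermediate
4 | [4-(benzyloxy)-2-(bromomethyl)phenoxy]triisopropylsilane | BrCc1cc(OCc2ccccc2)ccc1O[Si](C(C)C)(C(C)C)C(C)C | intermediate
5 | 2-methylcyclohex-2-en-1-one | CC1=CCCCC1=O | starting material
6 | dimethylaluminium (S)-2,3-dimethylcyclohex-1-en-1-olate | C[Al](C)OC1=C(C)[C@@H](C)CCC1 | intermediate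
7 | lithium trimethyl[(S)-2,3-dimethylcyclohex-1-en-1-olato]aluminate | [Li+].C[Al-](C)(C)OC1=C(C)[C@@H](C)CCC1 | intermediate
8 | (2R,3S)-2-(ArCH2)-2,3-dimethylcyclohexan-1-one | O=C1CCC[C@H](C)[C@@]1(C)Cc1cc(OCc2ccccc2)ccc1O[Si](C(C)C)(C(C)C)C(C)C | intermediate
9 | potassium (5S,6R)-6-(ArCH2)-5,6-dimethylcyclohex-1-en-1-olate | [K]OC1=CCC[C@H](C)[C@@]1(C)Cc1cc(OCc2ccccc2)ccc1O[Si](C(C)C)(C(C)C)C(C)C | intermediate
10 | (5S,6R)-6-(ArCH2)-5,6-dimethylcyclohex-1-en-1-yl trifluoromethanesulfonate | O=S(=O)(OC1=CCC[C@H](C)[C@@]1(C)Cc1cc(OCc2ccccc2)ccc1O[Si](C(C)C)(C(C)C)C(C)C)C(F)(F)F | intermediate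
11 | vinylboronic acid pinacol ester | C=CB1OC(C)(C)C(C)(C)O1 | starting material
12 | ring C diene, [4-(benzyloxy)-2-{[(1R,6S)-2-ethenyl-1,6-dimethylcyclohex-2-en-1-yl]methyl}phenoxy]triisopropylsilane | C=CC1=CCC[C@H](C)[C@@]1(C)Cc1cc(OCc2ccccc2)ccc1O[Si](C(C)C)(C(C)C)C(C)C | intermediate
13 | methacrolein | CC(=C)C=O | starting material
14 | (1S,5R,6S)-5-(ArCH2)-1,5,6-trimethyl-1,2,3,5,6,7,8,8a-octahydronaphthalene-1-carbaldehyde, C-8a epimers | O=C[C@@]1(C)CCC=C2C1CC[C@H](C)[C@@]2(C)Cc1cc(OCc3ccccc3)ccc1O[Si](C(C)C)(C(C)C)C(C)C | intermediate
15 | (1S,5R,6S)-5-(ArCH2)-1,5,6-trimethyl-1,2,3,4,5,6,7,8-octahydronaphthalene-1-carbaldehyde | O=C[C@@]1(C)CCCC2=C1CC[C@H](C)[C@@]2(C)Cc1cc(OCc3ccccc3)ccc1O[Si](C(C)C)(C(C)C)C(C)C | intermediate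
16 | (1R,5R,6S)-5-(ArCH2)-1-(2-methoxyethenyl)-1,5,6-trimethyl-1,2,3,4,5,6,7,8-octahydronaphthalene, E/Z | COC=C[C@@]1(C)CCCC2=C1CC[C@H](C)[C@@]2(C)Cc1cc(OCc3ccccc3)ccc1O[Si](C(C)C)(C(C)C)C(C)C | intermediate
17 | 2-(Oct)acetaldehyde | O=CC[C@@]1(C)CCCC2=C1CC[C@H](C)[C@@]2(C)Cc1cc(OCc3ccccc3)ccc1O[Si](C(C)C)(C(C)C)C(C)C | intermediate
18 | (S)-2-methylcyclohex-2-en-1-ol | CC1=CCCC[C@@H]1O | intermediate
19 | (S)-tert-butyldimethyl[(2-methylcyclohex-2-en-1-yl)oxy]silane | CC1=CCCC[C@@H]1O[Si](C)(C)C(C)(C)C | intermediate
20 | (S)-4-[(tert-butyldimethylsilyl)oxy]-3-methylcyclohex-2-en-1-one | O=C1CC[C@H](O[Si](C)(C)C(C)(C)C)C(C)=C1 | intermediate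
21 | 5-bromo-2-methylpent-2-ene | CC(C)=CCCBr | starting material
22 | (4-methylpent-3-en-1-yl)magnesium bromide | CC(C)=CCC[Mg]Br | intermediate
23 | (3S,4S)-4-(TBSO)-3-methyl-3-(4-methylpent-3-en-1-yl)-1-[(trimethylsilyl)oxy]cyclohex-1-ene | C[Si](C)(C)OC1=C[C@](C)(CCC=C(C)C)[C@@H](O[Si](C)(C)C(C)(C)C)CC1 | intermediate
24 | lithium (3S,4S)-4-(TBSO)-3-methyl-3-(4-methylpent-3-en-1-yl)cyclohex-1-en-1-olate | [Li]OC1=C[C@](C)(CCC=C(C)C)[C@@H](O[Si](C)(C)C(C)(C)C)CC1 | intermediate
25 | (3S,4S)-4-(TBSO)-2-[1-hydroxy-2-(Oct)ethyl]-3-methyl-3-(4-methylpent-3-en-1-yl)cyclohexan-1-one, epimers at C-2 and the carbinol carbon | O=C1CC[C@H](O[Si](C)(C)C(C)(C)C)[C@@](C)(CCC=C(C)C)C1C(O)C[C@@]1(C)CCCC2=C1CC[C@H](C)[C@@]2(C)Cc1cc(OCc3ccccc3)ccc1O[Si](C(C)C)(C(C)C)C(C)C | intermediate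
26 | methanesulfonate of 25 | O=C1CC[C@H](O[Si](C)(C)C(C)(C)C)[C@@](C)(CCC=C(C)C)C1C(OS(C)(=O)=O)C[C@@]1(C)CCCC2=C1CC[C@H](C)[C@@]2(C)Cc1cc(OCc3ccccc3)ccc1O[Si](C(C)C)(C(C)C)C(C)C | intermediate
27 | (3S,4S)-4-(TBSO)-3-methyl-3-(4-methylpent-3-en-1-yl)-2-[2-(Oct)ethylidene]cyclohexan-1-one | O=C1CC[C@H](O[Si](C)(C)C(C)(C)C)[C@@](C)(CCC=C(C)C)C1=CC[C@@]1(C)CCCC2=C1CC[C@H](C)[C@@]2(C)Cc1cc(OCc3ccccc3)ccc1O[Si](C(C)C)(C(C)C)C(C)C | intermediate
28 | (3S,4S)-4-(TBSO)-3-methyl-3-(4-methylpent-3-en-1-yl)-2-[2-(Oct)ethyl]cyclohexan-1-one, C-2 epimers | O=C1CC[C@H](O[Si](C)(C)C(C)(C)C)[C@@](C)(CCC=C(C)C)C1CC[C@@]1(C)CCCC2=C1CC[C@H](C)[C@@]2(C)Cc1cc(OCc3ccccc3)ccc1O[Si](C(C)C)(C(C)C)C(C)C | intermediate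
29 | (2S,3S,4S)-4-(TBSO)-3-methyl-3-(4-methylpent-3-en-1-yl)-2-[2-(Oct)ethyl]cyclohexan-1-one | O=C1CC[C@H](O[Si](C)(C)C(C)(C)C)[C@@](C)(CCC=C(C)C)[C@@H]1CC[C@@]1(C)CCCC2=C1CC[C@H](C)[C@@]2(C)Cc1cc(OCc3ccccc3)ccc1O[Si](C(C)C)(C(C)C)C(C)C | intermediate
30 | TBS ether of (1S,2S,3R)-2-methyl-4-methylidene-2-(4-methylpent-3-en-1-yl)-3-[2-(Oct)ethyl]cyclohexan-1-ol | C=C1CC[C@H](O[Si](C)(C)C(C)(C)C)[C@@](C)(CCC=C(C)C)[C@@H]1CC[C@@]1(C)CCCC2=C1CC[C@H](C)[C@@]2(C)Cc1cc(OCc3ccccc3)ccc1O[Si](C(C)C)(C(C)C)C(C)C | intermediate
31 | phenol: 30 with the benzyloxy group replaced by hydroxyl | C=C1CC[C@H](O[Si](C)(C)C(C)(C)C)[C@@](C)(CCC=C(C)C)[C@@H]1CC[C@@]1(C)CCCC2=C1CC[C@H](C)[C@@]2(C)Cc1cc(O)ccc1O[Si](C(C)C)(C(C)C)C(C)C | intermediate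
32 | sodium aryl sulfate: 31 with the hydroxyl converted into OSO3Na | C=C1CC[C@H](O[Si](C)(C)C(C)(C)C)[C@@](C)(CCC=C(C)C)[C@@H]1CC[C@@]1(C)CCCC2=C1CC[C@H](C)[C@@]2(C)Cc1cc(OS(=O)(=O)[O-])ccc1O[Si](C(C)C)(C(C)C)C(C)C.[Na+] | intermediate
33 | CNP0426156.3, (1S,2S,3R)-3-{2-[(1R,5R,6S)-5-{[2-hydroxy-5-(sulfooxy)phenyl]methyl}-1,5,6-trimethyl-1,2,3,4,5,6,7,8-octahydronaphthalen-1-yl]ethyl}-2-methyl-4-methylidene-2-(4-methylpent-3-en-1-yl)cyclohexan-1-ol | C=C1CC[C@H](O)[C@@](C)(CCC=C(C)C)[C@@H]1CC[C@@]1(C)CCCC2=C1CC[C@H](C)[C@@]2(C)Cc1cc(OS(=O)(=O)O)ccc1O | target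

## Step count and least certain steps

Total: 21 steps. Longest linear sequence: 17 steps (1–10, then 15–21); the ring A branch (11–14) joins at step 15.

Step 7 (key step). The bulky chiral Lewis acid may not bring methacrolein onto the hindered s-cis diene fast enough, so that acid-induced oligomerisation of the diene, loss of regiocontrol, or a background reaction that erodes facial selection could compete. Fallback, setting out from 12 and returning at 15: methacrolein would be activated with the small achiral promoter Me2AlCl (CH2Cl2, −78 → 0 °C), a combination long used for vinylcyclohexenes. Reagent control at the quaternary carbon is then replaced by separation. The adduct would be 14 together with its epimer at the quaternary carbon, the (1R)-aldehyde F1. After the alkene shift of step 8, 15 and its quaternary-carbon epimer F2 are diastereomers (ring C is already enantiopure) and would be separated by chromatography.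

Step 8. The equilibrium may stop short, leaving the two trisubstituted positional isomers, or the tertiary cation may be captured by the arene ortho carbon. Fallback without any cation, from 14 to 15: a Schenck ene reaction with singlet oxygen (O2, tetraphenylporphyrin, light, CH2Cl2; then PPh3) would give two allylic alcohols, the secondary alcohol with the alkene already in the ring fusion F3 and the tertiary alcohol with the alkene moved the other way F4. The Burgess reagent should dehydrate both to the same homoannular diene F5. Diimide (dipotassium azodicarboxylate, AcOH) would then reduce only its disubstituted alkene, giving 15.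

Step 4. Alkylation of the aluminate by the ortho-silyloxy benzylic bromide may be slow at a centre that becomes quaternary, allowing proton transfer or O-alkylation, and the enantioselectivity of the methyl addition may be incomplete. Fallback, from 5 to 8 in two flasks: the conjugate addition is run alone and the aluminium enolate trapped with Me3SiCl/Et3N as the isolable (S)-2,3-dimethyl-1-[(trimethylsilyl)oxy]cyclohexene F6. MeLi in THF then gives the lithium enolate, which is alkylated with 4 in the presence of DMPU to give 8.

Step 13. Hydrogen abstraction may also occur at the carbon bearing the silyloxy group or at the methyl group, and over-oxidation may lower the return. Fallback, which does not use 18 and 19 and returns at 20: it sets out from commercial 3-ethoxycyclohex-2-en-1-one F7, which replaces 5 as the source of ring A. The kinetic enolate (LDA, −78 °C) is hydroxylated with an enantiopure (camphorsulfonyl)oxaziridine to (S)-3-ethoxy-6-hydroxycyclohex-2-en-1-one F8, which is silylated to its TBS ether F9. MeLi followed by dilute acid (carbonyl addition, enol ether hydrolysis, loss of water) gives 20.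

Step 15. The hindered lithium enolate may deprotonate the α-CH2 of the aldehyde instead of adding to it, returning both partners, and the adduct may revert on warming. Fallback with a non-basic electrophile, from 16 and 23 to 27: 16 is converted with methanol and pyridinium tosylate into the dimethyl acetal of 17, F10. A Mukaiyama-type addition of 23 to F10 with catalytic Me3SiOTf at −78 °C would give the β-methoxy ketone F11, from which DBU eliminates methanol to give 27.

Step 17. Protonation may occur from the wrong face and the thermodynamic preference for the equatorial link may be too small for a clean equilibration. Fallback under kinetic control, from 27 to 29: conjugate hydrosilylation (Et3SiH, Rh(PPh3)3Cl) gives the isolated triethylsilyl enol ether F12. MeLi releases the lithium enolate, which is protonated at −78 °C with a hindered phenol from the face opposite the pseudoaxial methyl.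

## Further compounds

F1 | step 7 | (1R,5R,6S)-5-(ArCH2)-1,5,6-trimethyl-1,2,3,5,6,7,8,8a-octahydronaphthalene-1-carbaldehyde, quaternary-carbon epimer of 14 | O=C[C@]1(C)CCC=C2C1CC[C@H](C)[C@@]2(C)Cc1cc(OCc3ccccc3)ccc1O[Si](C(C)C)(C(C)C)C(C)C
F2 | step 7 | (1R,5R,6S)-5-(ArCH2)-1,5,6-trimethyl-1,2,3,4,5,6,7,8-octahydronaphthalene-1-carbaldehyde, quaternary-carbon epimer of 15 | O=C[C@]1(C)CCCC2=C1CC[C@H](C)[C@@]2(C)Cc1cc(OCc3ccccc3)ccc1O[Si](C(C)C)(C(C)C)C(C)C
F3 | step 8 | 4-hydroxy derivative of 15 (secondary allylic alcohol, alkene C-4a/C-8a) | O=C[C@@]1(C)CCC(O)C2=C1CC[C@H](C)[C@@]2(C)Cc1cc(OCc3ccccc3)ccc1O[Si](C(C)C)(C(C)C)C(C)C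
F4 | step 8 | 4a-hydroxy-1,2,4a,5,6,7,8,8a-octahydro isomer (tertiary allylic alcohol, alkene C-3/C-4) | O=C[C@@]1(C)CC=CC2(O)C1CC[C@H](C)[C@@]2(C)Cc1cc(OCc3ccccc3)ccc1O[Si](C(C)C)(C(C)C)C(C)C
F5 | step 8 | (1S,5R,6S)-5-(ArCH2)-1,5,6-trimethyl-1,2,5,6,7,8-hexahydronaphthalene-1-carbaldehyde (diene C-3/C-4 and C-4a/C-8a) | O=C[C@@]1(C)CC=CC2=C1CC[C@H](C)[C@@]2(C)Cc1cc(OCc3ccccc3)ccc1O[Si](C(C)C)(C(C)C)C(C)C
F6 | step 4 | (S)-2,3-dimethyl-1-[(trimethylsilyl)oxy]cyclohex-1-ene | C[Si](C)(C)OC1=C(C)[C@@H](C)CCC1
F7 | step 13 | 3-ethoxycyclohex-2-en-1-one (new starting material) | CCOC1=CC(=O)CCC1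
F8 | step 13 | (S)-3-ethoxy-6-hydroxycyclohex-2-en-1-one | CCOC1=CC(=O)[C@@H](O)CC1
F9 | step 13 | (S)-6-[(tert-butyldimethylsilyl)oxy]-3-ethoxycyclohex-2-en-1-one | CCOC1=CC(=O)[C@@H](O[Si](C)(C)C(C)(C)C)CC1
F10 | step 15 | dimethyl acetal of 17 | COC(OC)C[C@@]1(C)CCCC2=C1CC[C@H](C)[C@@]2(C)Cc1cc(OCc3ccccc3)ccc1O[Si](C(C)C)(C(C)C)C(C)C
F11 | step 15 | methyl ether of 25 (β-methoxy ketone, epimers) | O=C1CC[C@H](O[Si](C)(C)C(C)(C)C)[C@@](C)(CCC=C(C)C)C1C(OC)C[C@@]1(C)CCCC2=C1CC[C@H](C)[C@@]2(C)Cc1cc(OCc3ccccc3)ccc1O[Si](C(C)C)(C(C)C)C(C)C
F12 | step 17 | triethylsilyl enol ether of 29 | CC[Si](CC)(CC)OC1=C(CC[C@@]2(C)CCCC3=C2CC[C@H](C)[C@@]3(C)Cc2cc(OCc4ccccc4)ccc2O[Si](C(C)C)(C(C)C)C(C)C)[C@](C)(CCC=C(C)C)[C@@H](O[Si](C)(C)C(C)(C)C)CC1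
A1 | alternative 1 | (1S,2S,3R)-3-{[(tert-butyldiphenylsilyl)oxy]methyl}-2-methyl-4-methylidene-2-(4-methylpent-3-en-1-yl)cyclohexan-1-ol | C=C1CC[C@H](O)[C@@](C)(CCC=C(C)C)[C@@H]1CO[Si](c1ccccc1)(c1ccccc1)C(C)(C)C
A2 | alternative 1 | tert-butyl{[(2Z)-5-[(2S,3S)-3-methyl-3-(4-methylpent-3-en-1-yl)oxiran-2-yl]-3-[(trimethylsilyl)methyl]pent-2-en-1-yl]oxy}diphenylsilane | C[Si](C)(C)C/C(=C\CO[Si](c1ccccc1)(c1ccccc1)C(C)(C)C)CC[C@@H]1O[C@@]1(C)CCC=C(C)C
A3 | alternative 2 | aldol adduct of the dimethyl ether series (epimers at the ring methine and the carbinol carbon) | O=C1CC[C@H](O[Si](C)(C)C(C)(C)C)[C@@](C)(CCC=C(C)C)C1C(O)C[C@@]1(C)CCCC2=C1CC[C@H](C)[C@@]2(C)Cc1cc(OC)ccc1OC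
A4 | alternative 2 | 2-[(1R,5R,6S)-5-[(2,5-dimethoxyphenyl)methyl]-1,5,6-trimethyl-1,2,3,4,5,6,7,8-octahydronaphthalen-1-yl]acetaldehyde | O=CC[C@@]1(C)CCCC2=C1CC[C@H](C)[C@@]2(C)Cc1cc(OC)ccc1OC
A5 | alternative 3 | (1R,2S,5R)-5-{2-[(tert-butyldiphenylsilyl)oxy]ethyl}-1,2,5-trimethyl-1,2,3,5,6,7,8,8a-octahydronaphthalene-1-carbaldehyde, C-8a epimers | O=C[C@]1(C)[C@@H](C)CC=C2C1CCC[C@]2(C)CCO[Si](c1ccccc1)(c1ccccc1)C(C)(C)C
A6 | alternative 3 | tert-butyl{2-[(1R)-2-ethenyl-1-methylcyclohex-2-en-1-yl]ethoxy}diphenylsilane | C=CC1=CCCC[C@]1(C)CCO[Si](c1ccccc1)(c1ccccc1)C(C)(C)C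
A7 | alternative 3 | (E)-2-methylbut-2-enal | C/C=C(\C)C=O
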